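Two questions stood on this flask, and I answered them in powers of ten.

in all of them: initiator 0.47 mM
- south-east: free monomer 18 mM; run made earlier
- south: free monomer 29 mM; run made earlier
- flask: free monomer 13 mM; time 4.0 h

| run | time / h | monomer in chains / % | free monomer / % |
|---|---|---|---|
| south-east | 1.00 | 61.6 | 37.7 |
| south-east | 2.00 | 84.5 | 15.1 |
| south-east | 3.00 | 93.6 | 6.0 |
| south-east | 4.00 | 98.3 | 3.1 |
| south | 1.00 | 61.4 | 38.5 |
| south | 2.00 | 83.6 | 15.4 |
| south | 3.00 | 94.1 | 6.4 |
| south | 4.00 | 97.0 | 3.3 |

(each reading ± 0.5 percentage points)

1. average number of monomer units in a chain (living and dead chains, two that joined counted as one) at 4.0 h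
2. part of the free monomer that has reacted at 4.0 h

- the average divides the monomer in chains by the number of chains, living and dead together; two radicals that join make one chain
- the numbers in the tables scatter by 0.5 percentage points (one standard deviation)
- the earlier runs do not show the number of chains; that part of a forecast is a guess

The runs at 18 mM and 29 mM of free monomer overlapped within the scatter, so I let the flask, with the same initiator, follow their curve. That curve was nearly straight in the logarithm, a pseudo-first-order fall. I therefore used the decade time τ, the hours free monomer takes to fall tenfold.

For the conversion in the flask, I took the south run's last reading, 96.7 %, as a lower bound. The first hour of the south-east run gave τ = 2.36 h. Held for 4.0 h, that gave my upper bound, 98.0 %. I tightened this with the mean reading at 3.00 h, 6.20 %. It gave τ = 2.48 h, longer than the first hour's. So I reckoned 2.45 % free at the end in the flask, a conversion of 97.5 %.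

The runs showed no chains, so I had no upper bound for the average. Two chains per charged initiator gave me a lower bound of 13.5.

The forecast said 97.2 % (96.2 % to 98 %), below my figure, and 28 units in a chain (14 to 90), saying of the chain length “This is a guess”.

The flask gave 97.6 % and 59.5 units, with 0.213 mM of dead chain.

    initiator → 2 initiating radical (k = 4.20 × 10⁻⁵ s⁻¹)
    free monomer + initiating radical → growing radical + monomer in chains (k = 6.83 × 10⁵ M⁻¹ s⁻¹)
    free monomer + growing radical → monomer in chains + growing radical, rate k3*[growing radical]*[free monomer] (k = 19700 M⁻¹ s⁻¹)
    2 growing radical → dead chain (k = 1.00 × 10⁸ M⁻¹ s⁻¹)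

At 4.00 h, free monomer in the flask had a half-life of 0.94 h by addition to growing radical, shorter than 2.7 h by addition to initiating radical. At 0.660 h the ratio of those two rates had been 50, and at 4.00 h it was 2.9. Taken over the 4.0 h, the flask's own τ came to 2.46 h. The neighbour flask with 0.19 mM of initiator kept 10.7 % of its free monomer over the same hours, so its τ was 4.12 h.

Readings and results stem from a simulated flask for substances that don't exist, noise included.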